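**Retrosynthetic overview**
- Feature: two bridge CH2 carbons each join C3 of a 4-hydroxy-2-pyrone ring to C3 or C5 of the central, fully substituted isobutyrylphloroglucinol ring. Between two enolic rings such a bridge forms and breaks through a pyrone 3-methide, so it is made here irreversibly on O-capped partners.
- Disconnections: first the five MOM ethers (global acid cleavage, last step). Then, as the key move, both arene C3-CH2 and C5-CH2 bonds at once by a two-directional Negishi coupling, with the arene carbons as electrophiles (C-Br) and the bridge carbons as nucleophiles (C-ZnCl).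
- Dibromide: phloroglucinol, Friedel-Crafts acylation, C3/C5 dibromination, tris-MOM ether.
- Zinc reagent: pyrone, C3 iodination, 4-O-MOM, I/Mg exchange with formaldehyde capture, chloride, zinc insertion. A 3-formylpyrone is avoided because its tricarbonyl anion is an ambident O-nucleophile and its 4-alkoxy derivative invites conjugate hydride attack.
- Rings: the benzene ring is bought. The only ring built is the 2-pyrone (step 5, silyl enol ether of pentan-3-one plus malonyl dichloride), made once and used twice. The key step closes no ring.

Key step: step 11

Remark on the chemistry: the target SMILES holds no stereocentre and no stereogenic double bond. The molecule is achiral, so no stereocontrol is needed and the route gives the single species drawn.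

**Step 1**
Reactants: 1 phloroglucinol; 2 isobutyryl chloride
Product: 3 2-methyl-1-(2,4,6-trihydroxyphenyl)propan-1-one (phlorisobutyrophenone)
Conditions: AlCl3 (3.5 equiv), CH2Cl2/PhNO2, 0 → 45 °C; aq HCl work-up
Reagents that add atoms: none
Why: Friedel-Crafts acylation of the very electron-rich ring should stop after one acyl group because the chelated aryl ketone deactivates the ring towards a second acylium ion.

**Step 2**
Reactants: 3 phlorisobutyrophenone
Product: 4 1-(3,5-dibromo-2,4,6-trihydroxyphenyl)-2-methylpropan-1-one
Conditions: NBS (2.0 equiv), MeCN, 0 °C, dark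
Reagents that add atoms: N-bromosuccinimide, O=C1CCC(=O)N1Br
Why: Electrophilic aromatic bromination can only strike the two free ring carbons C3 and C5, each activated by ortho and para hydroxyls, and exactly two equivalents of NBS should prevent ipso attack and dienone formation.

**Step 3**
Reactants: 4 dibromophlorisobutyrophenone
Product: 5 1-[3,5-dibromo-2,4,6-tris(methoxymethoxy)phenyl]-2-methylpropan-1-one
Conditions: NaH (3.3 equiv), MOMCl (3.6 equiv), DMF, 0 °C → rt
Reagents that add atoms: chloromethyl methyl ether (MOMCl), COCCl
Why: In this Williamson-type O-alkylation, full deprotonation breaks the ketone-phenol hydrogen bonds, and the hard oxocarbenium-like electrophile reacts at oxygen rather than at the fully substituted ring carbons.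

**Step 4**
Reactants: 6 pentan-3-one
Product: 7 (Z)-3-(trimethylsilyloxy)pent-2-ene (mainly Z; the geometry is lost in step 5)
Conditions: TMSOTf (1.1 equiv), Et3N (1.3 equiv), CH2Cl2, 0 °C; distillation
Reagents that add atoms: trimethylsilyl triflate, C[Si](C)(C)OS(=O)(=O)C(F)(F)F
Why: Soft enolisation and O-silylation of a symmetrical ketone gives a single regioisomer and supplies the neutral carbon nucleophile that malonyl dichloride needs, since the free ketone reacts unselectively with it.

**Step 5**
Reactants: 7 silyl enol ether; 8 malonyl dichloride
Product: 10 6-ethyl-4-hydroxy-5-methyl-2H-pyran-2-one, via keto acid chloride 9 (not isolated)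
Conditions: Et2O, -78 °C → rt
Reagents that add atoms: none
Why: C-acylation of the silyl enol ether by one acyl chloride gives 9, whose ethyl-ketone enol oxygen is acylated by the second acyl chloride in a six-membered enol lactonisation, and tautomerisation then gives the 4-hydroxy-2-pyrone, a known pyrone synthesis from enol silanes and malonyl dichloride.

**Step 6**
Reactants: 10 pyrone
Product: 11 6-ethyl-4-hydroxy-3-iodo-5-methyl-2H-pyran-2-one
Conditions: NIS (1.05 equiv), MeCN, rt, dark
Reagents that add atoms: N-iodosuccinimide, O=C1CCC(=O)N1I
Why: Electrophilic iodination occurs at C3, which is the enolic carbon between the two oxygenated positions and the only ring C-H, so the halogen marks without ambiguity the carbon that will bear the bridge.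

**Step 7**
Reactants: 11 3-iodopyrone
Product: 12 6-ethyl-3-iodo-4-(methoxymethoxy)-5-methyl-2H-pyran-2-one
Conditions: MOMCl (1.3 equiv), iPr2NEt (1.5 equiv), CH2Cl2, 0 °C
Reagents that add atoms: chloromethyl methyl ether (MOMCl), COCCl
Why: O-alkylation of the pyronate anion under basic conditions normally takes place at O4 and keeps the 2-pyrone chromophore, and any O2 isomer should be removable by chromatography.

**Step 8**
Reactants: 12 3-iodo-4-MOM-pyrone
Product: 14 6-ethyl-3-(hydroxymethyl)-4-(methoxymethoxy)-5-methyl-2H-pyran-2-one, via pyron-3-ylmagnesium chloride 13 (not isolated)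
Conditions: iPrMgCl·LiCl (1.1 equiv), THF, -40 °C; monomeric CH2O (cracked paraformaldehyde, THF solution, excess), -40 → 0 °C; aq NH4Cl
Reagents that add atoms: isopropylmagnesium chloride-lithium chloride, CC(C)[Mg]Cl.[Li+].[Cl-] (Mg and Cl of 13 only); formaldehyde, C=O
Why: Iodine-magnesium exchange on a cyclic alpha-iodo-beta-alkoxy enoate is fast at low temperature, is helped by chelation from the MOM oxygen, and cannot beta-eliminate inside the ring, so 1,2-addition of 13 to formaldehyde should install the future bridge carbon directly at the alcohol oxidation level.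

**Step 9**
Reactants: 14 hydroxymethylpyrone
Product: 16 3-(chloromethyl)-6-ethyl-4-(methoxymethoxy)-5-methyl-2H-pyran-2-one, via mesylate 15 (not isolated)
Conditions: MsCl (1.2 equiv), LiCl (3 equiv), 2,4,6-collidine (1.5 equiv), DMF, 0 °C
Reagents that add atoms: methanesulfonyl chloride, CS(=O)(=O)Cl (atoms of 15 only); lithium chloride, [Li+].[Cl-]
Why: The Collington-Meyers conversion of an allylic or benzylic alcohol proceeds by mesylation and then SN2 displacement by chloride, and it runs under buffered, acid-free conditions that the MOM acetal should survive.

**Step 10**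
Reactants: 16 chloromethylpyrone
Product: 17 {[6-ethyl-4-(methoxymethoxy)-5-methyl-2-oxo-2H-pyran-3-yl]methyl}zinc chloride (LiCl complex; THF solution titrated with iodine)
Conditions: Zn dust (2 equiv, activated), LiCl (1.5 equiv), THF, 0 → 25 °C, slow addition of 16
Reagents that add atoms: zinc, [Zn]
Why: LiCl-promoted direct insertion of zinc into benzylic and heterobenzylic chlorides tolerates esters and acetals, and because a chloride reacts more slowly than a bromide, Wurtz-type coupling on the metal surface stays low.

**Step 11**
Reactants: 5 tris-MOM dibromide; 17 pyron-3-ylmethylzinc chloride (2.6 equiv)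
Product: 19 penta-MOM ether 3,3'-{[5-(2-methylpropanoyl)-2,4,6-tris(methoxymethoxy)-1,3-phenylene]bis(methylene)}bis[6-ethyl-4-(methoxymethoxy)-5-methyl-2H-pyran-2-one], via monocoupled aryl bromide 18 (not isolated)
Conditions: SPhos Pd G3 (5 mol %), SPhos (5 mol %), THF, 50 °C, 17 added by syringe pump over several hours
Reagents that add atoms: none
Why: Ligated Pd(0) inserts into one C-Br bond of 5, the zinc reagent hands over its CH2 group, and reductive elimination forms the arene C3-CH2 bond of 18, which then passes through the same cycle at C5-Br to give 19. The closest known reaction type is the Negishi sp2-sp3 coupling of benzylic and heterobenzylic zinc chlorides with di-ortho-substituted, electron-rich aryl bromides under bulky dialkylbiarylphosphine or carbene ligands. No ring is closed and no stereocentre is formed, so only chemoselectivity and completeness of the double coupling are at stake. The isobutyryl group is meta to both bromides and gives only inductive help, but the crowded MOM ethers of the hexasubstituted ring are twisted out of conjugation, which lowers their donation, and the electron-rich ligand supplies the remaining drive for oxidative addition. The bridge carbon has no beta-hydrogen, the zinc reagent is too mild to add to the lactone or the flanked ketone, and bond formation at CH2 rather than at pyrone C4 of an eta-3 form is secured because only that path keeps the pyrone pi system and avoids a quaternary carbon. Slow addition keeps the zinc concentration low, which suppresses double transmetalation (homocoupling) and reduction of C-Br, and since all five oxygens are capped no pyrone 3-methide can arise, so the new bonds cannot exchange.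

**Step 12**
Reactants: 19 penta-MOM ether
Product: 20 3,3'-{[2,4,6-trihydroxy-5-(2-methylpropanoyl)-1,3-phenylene]bis(methylene)}bis(6-ethyl-4-hydroxy-5-methyl-2H-pyran-2-one) (target CNP0277086.0)
Conditions: HCl (1.25 M in MeOH), CH2Cl2, 0 °C → rt
Reagents that add atoms: none
Why: Acid-catalysed acetal exchange with methanol unmasks the two pyrone and three phenol oxygens, every nucleophilic ring carbon is already substituted so the released C1 unit cannot build new bridges, and the dilute cold acid should keep ipso-protonation and bridge cleavage out of reach.

**Compound list**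
1 | phloroglucinol | Oc1cc(O)cc(O)c1 | starting material
2 | isobutyryl chloride | CC(C)C(=O)Cl | starting material
3 | 2-methyl-1-(2,4,6-trihydroxyphenyl)propan-1-one | CC(C)C(=O)c1c(O)cc(O)cc1O | intermediate
4 | 1-(3,5-dibromo-2,4,6-trihydroxyphenyl)-2-methylpropan-1-one | CC(C)C(=O)c1c(O)c(Br)c(O)c(Br)c1O | intermediate
5 | 1-[3,5-dibromo-2,4,6-tris(methoxymethoxy)phenyl]-2-methylpropan-1-one | CC(C)C(=O)c1c(OCOC)c(Br)c(OCOC)c(Br)c1OCOC | intermediate
6 | pentan-3-one | CCC(=O)CC | starting material
7 | (Z)-3-(trimethylsilyloxy)pent-2-ene | C/C=C(\O[Si](C)(C)C)CC | intermediate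
8 | malonyl dichloride | O=C(Cl)CC(=O)Cl | starting material
9 | 4-methyl-3,5-dioxoheptanoyl chloride (not isolated) | CCC(=O)C(C)C(=O)CC(=O)Cl | intermediate
10 | 6-ethyl-4-hydroxy-5-methyl-2H-pyran-2-one | CCc1oc(=O)cc(O)c1C | intermediate
11 | 6-ethyl-4-hydroxy-3-iodo-5-methyl-2H-pyran-2-one | CCc1oc(=O)c(I)c(O)c1C | intermediate
12 | 6-ethyl-3-iodo-4-(methoxymethoxy)-5-methyl-2H-pyran-2-one | CCc1oc(=O)c(I)c(OCOC)c1C | intermediate
13 | [6-ethyl-4-(methoxymethoxy)-5-methyl-2-oxo-2H-pyran-3-yl]magnesium chloride (not isolated) | CCc1oc(=O)c([Mg]Cl)c(OCOC)c1C | intermediate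
14 | 6-ethyl-3-(hydroxymethyl)-4-(methoxymethoxy)-5-methyl-2H-pyran-2-one | CCc1oc(=O)c(CO)c(OCOC)c1C | intermediate
15 | [6-ethyl-4-(methoxymethoxy)-5-methyl-2-oxo-2H-pyran-3-yl]methyl methanesulfonate (not isolated) | CCc1oc(=O)c(COS(C)(=O)=O)c(OCOC)c1C | intermediate
16 | 3-(chloromethyl)-6-ethyl-4-(methoxymethoxy)-5-methyl-2H-pyran-2-one | CCc1oc(=O)c(CCl)c(OCOC)c1C | intermediate
17 | {[6-ethyl-4-(methoxymethoxy)-5-methyl-2-oxo-2H-pyran-3-yl]methyl}zinc chloride | CCc1oc(=O)c(C[Zn]Cl)c(OCOC)c1C | intermediate
18 | 3-{[3-bromo-5-(2-methylpropanoyl)-2,4,6-tris(methoxymethoxy)phenyl]methyl}-6-ethyl-4-(methoxymethoxy)-5-methyl-2H-pyran-2-one (not isolated) | CCc1oc(=O)c(Cc2c(OCOC)c(Br)c(OCOC)c(C(=O)C(C)C)c2OCOC)c(OCOC)c1C | intermediate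
19 | penta-MOM ether of the target | CCc1oc(=O)c(Cc2c(OCOC)c(Cc3c(OCOC)c(C)c(CC)oc3=O)c(OCOC)c(C(=O)C(C)C)c2OCOC)c(OCOC)c1C | intermediate
20 | 3,3'-{[2,4,6-trihydroxy-5-(2-methylpropanoyl)-1,3-phenylene]bis(methylene)}bis(6-ethyl-4-hydroxy-5-methyl-2H-pyran-2-one) | CCc1oc(=O)c(Cc2c(O)c(Cc3c(O)c(C)c(CC)oc3=O)c(O)c(C(=O)C(C)C)c2O)c(O)c1C | target

**Step count**
Total step count: 12. Longest linear sequence: 9 (steps 4 to 12).

**Steps most likely to fail**

1. **Step 11.**
   - What may go wrong: the coupling may stall after the first bond because the remaining C-Br site is shielded even more strongly. Reduction of C-Br, homocoupling of the zinc reagent, and zinc-halide-promoted loss of the vinylogous-ester MOM group (which would protonate the zinc reagent) may also compete.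
   - Fallback: this leaves cross-coupling altogether and sets out from 10 and 3. Compound 10 is aminomethylated with Eschenmoser's salt (CH2Cl2, rt) to the Mannich base 3-[(dimethylamino)methyl]-6-ethyl-4-hydroxy-5-methyl-2H-pyran-2-one F1.
   - Warming F1 with half an equivalent of 3 (MeCN, NaOAc) expels the amine to give 6-ethyl-5-methyl-3-methylidenepyran-2,4-dione F2. This is trapped in turn by C3 and C5 of 3, and the route is rejoined directly at 20.
   - Cost: this is the classical, reversible methylene bridging, so statistical by-products have to be removed by chromatography.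

2. **Step 10.**
   - What may go wrong: Wurtz-type dimerisation may occur on the zinc surface. The chloride may ionise, assisted by the 4-alkoxy donor, and be captured by the neighbouring MOM oxygen. Insertion may also be sluggish.
   - Fallback: this sets out from 16 and replaces zinc by boron. Palladium-catalysed borylation of the benzylic-type chloride (B2pin2, KOAc, dioxane) gives 6-ethyl-4-(methoxymethoxy)-5-methyl-3-[(4,4,5,5-tetramethyl-1,3,2-dioxaborolan-2-yl)methyl]-2H-pyran-2-one F3.
   - F3 can be stored and purified, and is joined twice to 5 by sp2-sp3 Suzuki-Miyaura coupling (Pd/SPhos, K3PO4, toluene/water). The route is rejoined at 19.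

3. **Step 8.**
   - What may go wrong: the Grignard reagent may add to the lactone carbonyl or to C6. Proton transfer from the 6-ethyl CH2 to the C3 carbanion may occur. Capture may be inefficient because formaldehyde oligomerises.
   - Fallback: this sets out from 12 and replaces the polar organometallic by a neutral Migita-Kosugi-Stille hydroxymethylation with (tributylstannyl)methanol (Pd(PPh3)4, dioxane, 90 °C). It gives 14 in one operation and rejoins the route there. It makes no compound outside the list (F0).

**Further compounds**
F1 | step 11 | 3-[(dimethylamino)methyl]-6-ethyl-4-hydroxy-5-methyl-2H-pyran-2-one | CCc1oc(=O)c(CN(C)C)c(O)c1C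
F2 | step 11 | 6-ethyl-5-methyl-3-methylidenepyran-2,4-dione | CCC1=C(C)C(=O)C(=C)C(=O)O1
F3 | step 10 | 6-ethyl-4-(methoxymethoxy)-5-methyl-3-[(4,4,5,5-tetramethyl-1,3,2-dioxaborolan-2-yl)methyl]-2H-pyran-2-one | CCc1oc(=O)c(CB2OC(C)(C)C(C)(C)O2)c(OCOC)c1C
F0 | step 8 | none | none
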